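**Retrosynthetic overview**

1. The target comes from nine-fold O-debenzylation of a perbenzylated digallate, made by double Steglich acylation of a 7,3'-diphenol that is freed from two MOM ethers; MOM (O-7, O-3') against benzyl (O-5, O-4', O-3) fixes the acylation pattern from the first steps.
2. Ring C is closed by the O1–C8a bond: the C2 lithium alkoxide of an open-chain 8-bromo-1,3-diarylpropan-1-ol adds to an aryne spanning C8–C8a, generated with LiTMP (cine substitution: bromine leaves C8, oxygen enters at C8a).
3. Enabling feature: in ring A, C8 carries only hydrogen and lies between the O1-bearing C8a and the oxygen-bearing C7. A bromine on C8 therefore has one ortho hydrogen (on C8a), the C7 oxygen polarises the C8–C8a aryne toward attack at C8a, and the C4–C3–C2 chain on the neighbouring C4a holds the alkoxide within reach of C8a only.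
4. The open-chain alcohol comes from zinc-chelate-controlled reduction of an α-benzyloxy aryl ketone (sets C2), made from a ring B aryl Grignard reagent and a Weinreb amide; the amide comes from an Evans glycolate alkylation (sets C3) with a ring A benzylic bromide derived from 5-bromo-2,4-dihydroxybenzaldehyde, whose chelated 2-OH and free 4-OH already distinguish O-5 from O-7.
5. Order of ring formation: rings A and B are bought as arenes; ring C is the only ring formed, in step 13.

Key step: step 13

Remark: flavan numbering (O1, C2, C3, C4, C4a, C5 to C8, C8a; ring B atoms primed) is used for the open-chain precursors too, and the target is assumed to be handled without base after step 16, because a catechol monoester can shift its acyl group to the neighbouring phenol.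

**Route**

Step 1
Reactants: 1 5-bromo-2,4-dihydroxybenzaldehyde
Product: 2 5-bromo-2-hydroxy-4-(methoxymethoxy)benzaldehyde
Conditions: MOMCl (1.05 equiv), K2CO3, acetone, 0 °C → rt
Reagents that add atoms: chloromethyl methyl ether (MOMCl), COCCl
Why: Williamson etherification in which the 2-OH is held in a hydrogen bond to the aldehyde, so that only the more acidic 4-OH (the future O-7) should be alkylated.

Step 2
Reactants: 2 5-bromo-2-hydroxy-4-(methoxymethoxy)benzaldehyde
Product: 3 2-(benzyloxy)-5-bromo-4-(methoxymethoxy)benzaldehyde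
Conditions: BnBr, K2CO3, DMF, 50 °C
Reagents that add atoms: benzyl bromide, BrCc1ccccc1
Why: Williamson etherification of the remaining chelated phenol under more forcing conditions, which marks the future O-5 with a group different from that on O-7.

Step 3
Reactants: 3 2-(benzyloxy)-5-bromo-4-(methoxymethoxy)benzaldehyde
Product: 4 [2-(benzyloxy)-5-bromo-4-(methoxymethoxy)phenyl]methanol
Conditions: NaBH4, MeOH/THF, 0 °C
Reagents that add atoms: none
Why: Borohydride reduction of an aryl aldehyde, which leaves the aryl bromide and both ethers untouched.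

Step 4
Reactants: 4 [2-(benzyloxy)-5-bromo-4-(methoxymethoxy)phenyl]methanol
Product: 5 1-(benzyloxy)-4-bromo-2-(bromomethyl)-5-(methoxymethoxy)benzene
Conditions: CBr4, PPh3, CH2Cl2, 0 °C; used crude
Reagents that add atoms: carbon tetrabromide, BrC(Br)(Br)Br
Why: Appel bromination under neutral conditions spares the MOM acetal, and the ring bromine meta to the benzylic carbon should temper ionisation of this electron-rich benzylic bromide.

Step 5
Reactants: 6 (R)-4-benzyloxazolidin-2-one, 7 2-(benzyloxy)acetyl chloride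
Product: 8 (R)-4-benzyl-3-[2-(benzyloxy)acetyl]oxazolidin-2-one
Conditions: Et3N, DMAP (cat.), CH2Cl2, 0 °C → rt
Reagents that add atoms: none
Why: DMAP-catalysed N-acylation of the oxazolidinone with an acid chloride, a standard entry to glycolate imides.

Step 6
Reactants: 8 (R)-4-benzyl-3-[2-(benzyloxy)acetyl]oxazolidin-2-one, 5 1-(benzyloxy)-4-bromo-2-(bromomethyl)-5-(methoxymethoxy)benzene
Product: 10 (R)-4-benzyl-3-[(S)-2-(benzyloxy)-3-[2-(benzyloxy)-5-bromo-4-(methoxymethoxy)phenyl]propanoyl]oxazolidin-2-one, via sodium Z-enolate 9 (not isolated)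
Conditions: NaHMDS, THF, −78 °C; then 5, −78 → −45 °C
Reagents that add atoms: none
Why: Evans glycolate alkylation in which the sodium-chelated Z-enolate is attacked by the benzylic bromide on the face away from the auxiliary benzyl group, which with the (R)-auxiliary should set the (S) centre that becomes C3.

Step 7
Reactants: 10 (R)-4-benzyl-3-[(S)-2-(benzyloxy)-3-[2-(benzyloxy)-5-bromo-4-(methoxymethoxy)phenyl]propanoyl]oxazolidin-2-one
Product: 11 (S)-2-(benzyloxy)-3-[2-(benzyloxy)-5-bromo-4-(methoxymethoxy)phenyl]-N-methoxy-N-methylpropanamide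
Conditions: MeNH(OMe)·HCl, AlMe3, CH2Cl2, −10 °C → rt; Rochelle salt work-up
Reagents that add atoms: N,O-dimethylhydroxylamine hydrochloride, CNOC.Cl
Why: Weinreb transamination with the aluminium amide cleaves the exocyclic imide carbonyl without enolising the α-alkoxy centre and returns the auxiliary.

Step 8
Reactants: 12 5-bromo-2-hydroxybenzaldehyde
Product: 13 2-(benzyloxy)-5-bromobenzaldehyde
Conditions: BnBr, K2CO3, DMF, rt
Reagents that add atoms: benzyl bromide, BrCc1ccccc1
Why: Williamson etherification that places the benzyl group on the oxygen para to bromine, the future O-4'.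

Step 9
Reactants: 13 2-(benzyloxy)-5-bromobenzaldehyde
Product: 15 2-(benzyloxy)-5-bromophenol, via aryl formate 14 (not isolated)
Conditions: mCPBA, CH2Cl2, rt; then K2CO3, MeOH, rt
Reagents that add atoms: 3-chloroperoxybenzoic acid (mCPBA), O=C(OO)c1cccc(Cl)c1
Why: Baeyer–Villiger (Dakin-type) oxidation in which the electron-rich ortho-alkoxyaryl group migrates to oxygen, followed by methanolysis of the formate to the phenol meta to bromine, the future O-3'.

Step 10
Reactants: 15 2-(benzyloxy)-5-bromophenol
Product: 16 1-(benzyloxy)-4-bromo-2-(methoxymethoxy)benzene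
Conditions: MOMCl, K2CO3, acetone, rt
Reagents that add atoms: chloromethyl methyl ether (MOMCl), COCCl
Why: Williamson etherification that gives O-3' the same base-stable acetal group as O-7.

Step 11
Reactants: 16 1-(benzyloxy)-4-bromo-2-(methoxymethoxy)benzene, 11 (S)-2-(benzyloxy)-3-[2-(benzyloxy)-5-bromo-4-(methoxymethoxy)phenyl]-N-methoxy-N-methylpropanamide
Product: 18 (S)-2-(benzyloxy)-3-[2-(benzyloxy)-5-bromo-4-(methoxymethoxy)phenyl]-1-[4-(benzyloxy)-3-(methoxymethoxy)phenyl]propan-1-one, via aryl Grignard reagent 17 (not isolated)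
Conditions: Mg, I2 (cat.), THF, 45 °C; then 11, THF, 0 °C → rt; aq. NH4Cl
Reagents that add atoms: none
Why: Weinreb ketone synthesis whose chelated tetrahedral intermediate stops over-addition and shields the α-centre, with a Grignard reagent that does not exchange with the ring A bromine.

Step 12
Reactants: 18 (S)-2-(benzyloxy)-3-[2-(benzyloxy)-5-bromo-4-(methoxymethoxy)phenyl]-1-[4-(benzyloxy)-3-(methoxymethoxy)phenyl]propan-1-one
Product: 19 (1R,2S)-2-(benzyloxy)-3-[2-(benzyloxy)-5-bromo-4-(methoxymethoxy)phenyl]-1-[4-(benzyloxy)-3-(methoxymethoxy)phenyl]propan-1-ol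
Conditions: Zn(BH4)2, Et2O/CH2Cl2, −30 → 0 °C
Reagents that add atoms: none
Why: Cram-chelate reduction in which zinc bridges the ketone and the α-benzyloxy oxygen and hydride enters from the side of the α-hydrogen, which should give the anti (1R,2S) alcohol, the open-chain form of the 2,3-trans flavan.

Step 13
Reactants: 19 (1R,2S)-2-(benzyloxy)-3-[2-(benzyloxy)-5-bromo-4-(methoxymethoxy)phenyl]-1-[4-(benzyloxy)-3-(methoxymethoxy)phenyl]propan-1-ol
Product: 21 (2R,3S)-3,5-bis(benzyloxy)-2-[4-(benzyloxy)-3-(methoxymethoxy)phenyl]-7-(methoxymethoxy)chromane, via aryne alkoxide 20 (not isolated)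
Conditions: LiTMP (3.5 equiv), THF (0.02 M), −78 → 0 °C; aq. NH4Cl
Reagents that add atoms: none
Why: LiTMP first makes the lithium alkoxide and then removes the only hydrogen ortho to bromine (C8a–H), loss of LiBr gives aryne 20 with its strained bond between C8 and C8a, the alkoxide oxygen held by the C4–C3–C2 chain on C4a adds in the ring plane to C8a, and the aryllithium left at C8 is protonated by tetramethylpiperidine or on work-up. The closest known reaction types are the cine substitution of ortho-haloanisoles through 3-alkoxyarynes, where the nucleophile ends up meta to the oxygen, and the ring closure of tethered amine and alkoxide nucleophiles onto arynes generated from meta-haloarenes with amide bases. Ring C closes in the 6-exo-dig mode on the in-plane π bond of the aryne. No new stereocentre is formed: C2 and C3 keep the configurations set in steps 12 and 6, because only the carbinol O–H bond and bonds of ring A change. The step needs site selectivity in aryne formation and in the addition: the MOM ether on C7 leaves the bromine a single ortho hydrogen, so only the C8–C8a aryne can form, and both the tether (attack at C8 would need a meta-bridged ring) and the inductive pull of the C7 oxygen, which places the developing carbanion at C8, direct the oxygen to C8a. The benzyl ether on O-3 removes the competing five-membered closure, and the hindered amide base should not add to the aryne itself.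

Step 14
Reactants: 21 (2R,3S)-3,5-bis(benzyloxy)-2-[4-(benzyloxy)-3-(methoxymethoxy)phenyl]-7-(methoxymethoxy)chromane
Product: 22 (2R,3S)-3,5-bis(benzyloxy)-2-[4-(benzyloxy)-3-hydroxyphenyl]chroman-7-ol
Conditions: HCl (cat.), MeOH/THF, 40 °C
Reagents that add atoms: none
Why: Acid-catalysed acetal exchange with methanol removes both aryl MOM ethers, while the benzyl ethers are inert and the mild conditions should not ionise the C2–O1 bond.

Step 15
Reactants: 22 (2R,3S)-3,5-bis(benzyloxy)-2-[4-(benzyloxy)-3-hydroxyphenyl]chroman-7-ol, 23 3,4,5-tris(benzyloxy)benzoic acid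
Product: 24 (2R,3S)-3,5-bis(benzyloxy)-2-[4-(benzyloxy)-3-{[3,4,5-tris(benzyloxy)benzoyl]oxy}phenyl]chroman-7-yl 3,4,5-tris(benzyloxy)benzoate
Conditions: 23 (2.4 equiv), EDC·HCl, DMAP, CH2Cl2, rt
Reagents that add atoms: none
Why: Steglich esterification of the only two free hydroxyl groups, the phenols on C7 and C3', all other oxygens being benzylated.

Step 16
Reactants: 24 (2R,3S)-3,5-bis(benzyloxy)-2-[4-(benzyloxy)-3-{[3,4,5-tris(benzyloxy)benzoyl]oxy}phenyl]chroman-7-yl 3,4,5-tris(benzyloxy)benzoate
Product: 25 catechin 7,3'-di-O-gallate, (2R,3S)-3,5-dihydroxy-2-[4-hydroxy-3-(3,4,5-trihydroxybenzoyloxy)phenyl]chroman-7-yl 3,4,5-trihydroxybenzoate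
Conditions: H2 (1 atm), Pd(OH)2/C, THF/EtOAc, rt; filtration, no base
Reagents that add atoms: none
Why: Catalytic hydrogenolysis should cleave all nine benzyl ethers under neutral conditions that leave the aryl esters, the chroman ring and both stereocentres alone.

**Compound list**

1 | 5-bromo-2,4-dihydroxybenzaldehyde | O=Cc1cc(Br)c(O)cc1O | starting material
2 | 5-bromo-2-hydroxy-4-(methoxymethoxy)benzaldehyde | O=Cc1cc(Br)c(OCOC)cc1O | intermediate
3 | 2-(benzyloxy)-5-bromo-4-(methoxymethoxy)benzaldehyde | O=Cc1cc(Br)c(OCOC)cc1OCc1ccccc1 | intermediate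
4 | [2-(benzyloxy)-5-bromo-4-(methoxymethoxy)phenyl]methanol | OCc1cc(Br)c(OCOC)cc1OCc1ccccc1 | intermediate
5 | 1-(benzyloxy)-4-bromo-2-(bromomethyl)-5-(methoxymethoxy)benzene | BrCc1cc(Br)c(OCOC)cc1OCc1ccccc1 | intermediate
6 | (R)-4-benzyloxazolidin-2-one | O=C1N[C@H](Cc2ccccc2)CO1 | starting material
7 | 2-(benzyloxy)acetyl chloride | O=C(Cl)COCc1ccccc1 | starting material
8 | (R)-4-benzyl-3-[2-(benzyloxy)acetyl]oxazolidin-2-one | O=C1OC[C@@H](Cc2ccccc2)N1C(=O)COCc1ccccc1 | intermediate
9 | sodium (Z)-enolate of 8 | [Na+].[O-]/C(=C\OCc1ccccc1)N1[C@H](Cc2ccccc2)COC1=O | intermediate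
10 | (R)-4-benzyl-3-[(S)-2-(benzyloxy)-3-[2-(benzyloxy)-5-bromo-4-(methoxymethoxy)phenyl]propanoyl]oxazolidin-2-one | O=C1OC[C@@H](Cc2ccccc2)N1C(=O)[C@@H](OCc1ccccc1)Cc1cc(Br)c(OCOC)cc1OCc1ccccc1 | intermediate
11 | (S)-2-(benzyloxy)-3-[2-(benzyloxy)-5-bromo-4-(methoxymethoxy)phenyl]-N-methoxy-N-methylpropanamide | CON(C)C(=O)[C@@H](OCc1ccccc1)Cc1cc(Br)c(OCOC)cc1OCc1ccccc1 | intermediate
12 | 5-bromo-2-hydroxybenzaldehyde | O=Cc1cc(Br)ccc1O | starting material
13 | 2-(benzyloxy)-5-bromobenzaldehyde | O=Cc1cc(Br)ccc1OCc1ccccc1 | intermediate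
14 | 2-(benzyloxy)-5-bromophenyl formate | O=COc1cc(Br)ccc1OCc1ccccc1 | intermediate
15 | 2-(benzyloxy)-5-bromophenol | Oc1cc(Br)ccc1OCc1ccccc1 | intermediate
16 | 1-(benzyloxy)-4-bromo-2-(methoxymethoxy)benzene | COCOc1cc(Br)ccc1OCc1ccccc1 | intermediate
17 | [4-(benzyloxy)-3-(methoxymethoxy)phenyl]magnesium bromide | COCOc1cc([Mg]Br)ccc1OCc1ccccc1 | intermediate
18 | (S)-2-(benzyloxy)-3-[2-(benzyloxy)-5-bromo-4-(methoxymethoxy)phenyl]-1-[4-(benzyloxy)-3-(methoxymethoxy)phenyl]propan-1-one | O=C(c1ccc(OCc2ccccc2)c(OCOC)c1)[C@@H](OCc1ccccc1)Cc1cc(Br)c(OCOC)cc1OCc1ccccc1 | intermediate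
19 | (1R,2S)-2-(benzyloxy)-3-[2-(benzyloxy)-5-bromo-4-(methoxymethoxy)phenyl]-1-[4-(benzyloxy)-3-(methoxymethoxy)phenyl]propan-1-ol | O[C@H](c1ccc(OCc2ccccc2)c(OCOC)c1)[C@@H](OCc1ccccc1)Cc1cc(Br)c(OCOC)cc1OCc1ccccc1 | intermediate
20 | lithium alkoxide of the C8–C8a aryne derived from 19 | [Li+].[O-][C@H](c1ccc(OCc2ccccc2)c(OCOC)c1)[C@@H](OCc1ccccc1)CC1=C(OCc2ccccc2)C=C(OCOC)C#C1 | intermediate
21 | (2R,3S)-3,5-bis(benzyloxy)-2-[4-(benzyloxy)-3-(methoxymethoxy)phenyl]-7-(methoxymethoxy)chromane | COCOc1cc(OCc2ccccc2)c3c(c1)O[C@H](c1ccc(OCc2ccccc2)c(OCOC)c1)[C@@H](OCc1ccccc1)C3 | intermediate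
22 | (2R,3S)-3,5-bis(benzyloxy)-2-[4-(benzyloxy)-3-hydroxyphenyl]chroman-7-ol | Oc1cc(OCc2ccccc2)c3c(c1)O[C@H](c1ccc(OCc2ccccc2)c(O)c1)[C@@H](OCc1ccccc1)C3 | intermediate
23 | 3,4,5-tris(benzyloxy)benzoic acid | O=C(O)c1cc(OCc2ccccc2)c(OCc2ccccc2)c(OCc2ccccc2)c1 | starting material
24 | (2R,3S)-3,5-bis(benzyloxy)-2-[4-(benzyloxy)-3-{[3,4,5-tris(benzyloxy)benzoyl]oxy}phenyl]chroman-7-yl 3,4,5-tris(benzyloxy)benzoate | O=C(Oc1cc(OCc2ccccc2)c3c(c1)O[C@H](c1ccc(OCc2ccccc2)c(OC(=O)c2cc(OCc4ccccc4)c(OCc4ccccc4)c(OCc4ccccc4)c2)c1)[C@@H](OCc1ccccc1)C3)c1cc(OCc2ccccc2)c(OCc2ccccc2)c(OCc2ccccc2)c1 | intermediate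
25 | catechin 7,3'-di-O-gallate | O=C(Oc1cc(O)c2c(c1)O[C@H](c1ccc(O)c(OC(=O)c3cc(O)c(O)c(O)c3)c1)[C@@H](O)C2)c1cc(O)c(O)c(O)c1 | target

**Step count and risks**

Total step count: 16.
Longest linear sequence: 12 steps from compound 1 (steps 1, 2, 3, 4, 6, 7, 11, 12, 13, 14, 15, 16).

Steps most likely to fail:

1. Step 13 (aryne ring closure). What may go wrong: metalation at C6 between the two ether oxygens followed by transfer of bromine between molecules, so that the bromine is lost before the aryne forms, or base-induced elimination of the O-3 benzyl ether. The fallback makes the same O1–C8a bond by palladium-catalysed ipso substitution instead of cine substitution. It sets out from compound 8 and comes back to the route at compound 21. Commercial 5-bromobenzene-1,3-diol would be formylated (POCl3, DMF, Vilsmeier–Haack) to 2-bromo-4,6-dihydroxybenzaldehyde F1. The operations of steps 1 to 4 would then give 2-bromo-6-hydroxy-4-(methoxymethoxy)benzaldehyde F2, 2-(benzyloxy)-6-bromo-4-(methoxymethoxy)benzaldehyde F3, [2-(benzyloxy)-6-bromo-4-(methoxymethoxy)phenyl]methanol F4 and 1-(benzyloxy)-3-bromo-2-(bromomethyl)-5-(methoxymethoxy)benzene F5. Alkylation of enolate 9, made from 8, with this bromide would give the regioisomeric imide F6. The operations of steps 7, 11 and 12 would give the regioisomeric Weinreb amide F7, the regioisomeric ketone F8 and the regioisomeric (1R,2S)-alcohol F9, which carries its bromine on C8a. Intramolecular aryl ether formation (Pd(OAc)2, 2-(di-tert-butylphosphino)-1,1'-binaphthyl, Cs2CO3, toluene, 70 °C) should then close ring C with retention at C2 and C3 and give 21.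

2. Step 12 (chelate-controlled reduction). What may go wrong: poor facial selectivity of hydride delivery because the MOM and benzyl ether oxygens compete with the α-benzyloxy oxygen for zinc, or enolisation of the α-alkoxy ketone before reduction. The fallback replaces substrate control by catalyst control: asymmetric transfer hydrogenation of 18 with RuCl(p-cymene)[(S,S)-TsDPEN] in HCO2H/Et3N. The catalyst recognises the aryl group of the ketone and should deliver hydride to the face that gives the (1R) carbinol regardless of chelation. It sets out from compound 18 and comes back at compound 19, and makes no new compound.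

3. Step 16 (global hydrogenolysis). What may go wrong: stalling at the hindered secondary 3-O-benzyl ether, so that the aryl esters stay for a long time beside the freed 4'-phenol, with migration of the galloyl group from O-3' to O-4'. The fallback is non-reductive cleavage of all nine benzyl ethers with BCl3 and pentamethylbenzene as cation scavenger in CH2Cl2 at −78 °C, quenched cold. These acidic, non-nucleophilic, low-temperature conditions should not allow acyl migration, though the benzylic C2–O1 bond could also be attacked, so the reaction time must be kept short. It sets out from compound 24 and comes back at compound 25, and makes no new compound.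

**Further compounds**

F1 | step 13 | 2-bromo-4,6-dihydroxybenzaldehyde | O=Cc1c(Br)cc(O)cc1O
F2 | step 13 | 2-bromo-6-hydroxy-4-(methoxymethoxy)benzaldehyde | O=Cc1c(Br)cc(OCOC)cc1O
F3 | step 13 | 2-(benzyloxy)-6-bromo-4-(methoxymethoxy)benzaldehyde | O=Cc1c(Br)cc(OCOC)cc1OCc1ccccc1
F4 | step 13 | [2-(benzyloxy)-6-bromo-4-(methoxymethoxy)phenyl]methanol | OCc1c(Br)cc(OCOC)cc1OCc1ccccc1
F5 | step 13 | 1-(benzyloxy)-3-bromo-2-(bromomethyl)-5-(methoxymethoxy)benzene | BrCc1c(Br)cc(OCOC)cc1OCc1ccccc1
F6 | step 13 | (R)-4-benzyl-3-[(S)-2-(benzyloxy)-3-[2-(benzyloxy)-6-bromo-4-(methoxymethoxy)phenyl]propanoyl]oxazolidin-2-one | O=C1OC[C@@H](Cc2ccccc2)N1C(=O)[C@@H](OCc1ccccc1)Cc1c(Br)cc(OCOC)cc1OCc1ccccc1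
F7 | step 13 | (S)-2-(benzyloxy)-3-[2-(benzyloxy)-6-bromo-4-(methoxymethoxy)phenyl]-N-methoxy-N-methylpropanamide | CON(C)C(=O)[C@@H](OCc1ccccc1)Cc1c(Br)cc(OCOC)cc1OCc1ccccc1
F8 | step 13 | (S)-2-(benzyloxy)-3-[2-(benzyloxy)-6-bromo-4-(methoxymethoxy)phenyl]-1-[4-(benzyloxy)-3-(methoxymethoxy)phenyl]propan-1-one | O=C(c1ccc(OCc2ccccc2)c(OCOC)c1)[C@@H](OCc1ccccc1)Cc1c(Br)cc(OCOC)cc1OCc1ccccc1
F9 | step 13 | (1R,2S)-2-(benzyloxy)-3-[2-(benzyloxy)-6-bromo-4-(methoxymethoxy)phenyl]-1-[4-(benzyloxy)-3-(methoxymethoxy)phenyl]propan-1-ol | O[C@H](c1ccc(OCc2ccccc2)c(OCOC)c1)[C@@H](OCc1ccccc1)Cc1c(Br)cc(OCOC)cc1OCc1ccccc1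
F0 | step 12 | none | none
F0 | step 16 | none | none
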